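The data are simulated with made-up constants.

The target reads 1 % after 2.00 min in Monday's run and 61 % after 50.0 min, but the question here is the earlier hump of intermediate C.

| flask | starting material | remark | time |
|---|---|---|---|
| Monday's | 0.37 M | run made earlier |  |
| Sunday's | 0.83 M | run made earlier |  |
| flask | 0.55 M |  | 80 min |

| run | time / min | intermediate C / % | target / % |
|---|---|---|---|
| Monday's | 0.500 | 38 | 0 |
| Monday's | 2.00 | 51 | 1 |
| Monday's | 10.0 | 5 | 45 |
| Monday's | 50.0 | 4 | 61 |
| Sunday's | 0.500 | 37 | 1 |
| Sunday's | 2.00 | 47 | 1 |
| Sunday's | 10.0 | 5 | 45 |
| Sunday's | 50.0 | 0 | 63 |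

(readings scatter by 1.5 percentage points)

- time up to 80 min at which intermediate C stands highest
- the amount of intermediate C, in percent of the starting material charged, at that time
- earliest time at which at least nineteen twentieths of that best amount are there, in min
- latest time at which they still are, in min

- the numbers in the tables scatter with a standard deviation of 1.5 percentage points

Which number must I know well? Not the charge: Sunday's is 2.24 times Monday's, yet after 10.0 min intermediate C reads 5 % in Monday's run and 5 % in Sunday's. Not the limit either: the highest readings stand at 2.00 min, far below 80 min. The speed of the fall matters, and it rests on a low reading carrying a scatter of 1.5 points.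

Taken as one exponential from 2.00 min to 10.0 min, the readings of intermediate C give a halving time of 2.39 min in Monday's run and 2.47 min in Sunday's. I carry their mean, 2.43 min, as the fall half-life, the time in which intermediate C halves on its way down. It gives a first-order fall rate of 0.285 min⁻¹. Run back to time zero, the mean fall line starts at 86.7 %. Its gap to the mean reading at 0.500 min gives a rise rate of 1.67 min⁻¹. For the flask, I commit to a peak at 1.28 min of 49.9 %.

The forecast, holding that “the steps look first order”, says 1.3 min and 52 %, 2.1 points above my height, with the window from 0.9 min to 1.9 min.

The flask gives 51.3 % at 1.35 min, with the window from 0.934 min to 1.91 min.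

    intermediate E → target (k = 0.00540 s⁻¹)
    starting material → intermediate A (k = 0.00460 s⁻¹)
    target ⇌ isomer of the product (K = 0.320, k = 0.00970 s⁻¹)
    starting material → intermediate C (k = 0.0190 s⁻¹)
    intermediate A ⇌ intermediate B (K = 1.10, k = 0.00520 s⁻¹)
    starting material + intermediate B → side product (k = 0.0170 L mol⁻¹ s⁻¹)
    intermediate C ⇌ intermediate D (K = 1.70, k = 0.00610 s⁻¹)
    intermediate D → intermediate E (k = 0.0200 s⁻¹)

In the flask at 0.487 min, intermediate C is made 4.51 times faster than it is used up, each step taken net, and the starting material is under a fiftieth of its charge after 2.73 min. Carried down from the peak, the fall half-life gives 7.70 % at 8.00 min, where the flask holds 8.91 %. The neighbour charged with 0.14 M peaks at 51.3 %, and its 80 min span 32.9 fall half-lives, at the end of which intermediate C stands at 0 %.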